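## Structural features

The target is a 1-aryl-1,2-dihydronaphthalene: aromatic ring A (C4a, C5–C8, C8a; OH on C6 and C7, OMe on C8) is fused to ring B (C1–C2–C3=C4–C4a–C8a), C1 carries ring C (3,4-dihydroxy-2-methoxyphenyl), and C2 and C3 each carry a 4-hydroxybenzoyl group. The two stereocentres, C1 (S) and C2 (S), are adjacent, with the C1 aryl and the C2 aroyl on the same face of ring B, and C3=C4 is an enone double bond conjugated with ring A. The fragile points are C2–H (α to a ketone and allylic, and the cis isomer is expected to be less stable than the trans isomer, in which both groups can stand pseudoaxial away from the C8 methoxy and the C3 aroyl), the dihydronaphthalene (oxidative aromatisation), the two catechols (air oxidation), and the C1–C2 bond whenever a free phenol para to C1 and a good enolate leaving group on C2 are present together (quinone-methide ring opening). The real difficulty is therefore twofold: absolute control at C1, a doubly benzylic methine with no functional group of its own, and a contra-thermodynamic cis relation at C2 that must be set late and then left alone. The feature that the key step exploits is that ring A and ring C are one and the same 2-methoxy-3,4-dioxygenated aryl group, bonded to C1 through the same ring carbon (C8a and C1'); ring A differs only by the bond C4a–C4. If that bond is absent and C2 carries two identical aroyl groups, C1 is a prochiral bis-aryl methine and the molecule is achiral, so closing C4–C4a onto one of the two enantiotopic rings creates C1 and nothing else. The attacking carbon (the future C4a) is para only to the middle oxygen of the trioxygenated ring, which as an open-chain ether is twisted out of conjugation by its two neighbours; the design therefore ties the 3,4-oxygens into a dioxole (acetonide) and places hydroxyl, not an amine, on C4 so that a catalytic chiral acid is not neutralised by the leaving group.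

## Logic of the disconnections

**22 ⇒ 21.** Only O–C bonds are cut: two catechol acetonides and two MOM ethers. The phenol para to C1 must stay masked while C2 still carries two acyl groups, so deprotection can only come after 21. The gain is that every earlier compound is non-phenolic and stable to air. The demand is heavy: C2–H of 21 is enolisable and cis is the less stable arrangement, so the acid must be cold and brief.

**21 ⇒ 19.** A second, identical aroyl group is added to C2; in the forward sense one C2–C(=O) bond is cleaved (retro-Claisen). With two identical aroyl groups C2 is not stereogenic, so 19 has C1 as its only stereocentre and the cis/trans question is removed from the ring closure. The forward step must cleave only a C2 aroyl group (the C3 aroyl is a vinyl ketone and cannot fragment), and the dienolate must take its proton at C2, not C4, from the face away from the C1 aryl.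

**19 ⇒ 17.** The bond C4–C4a is cut, the one bond that distinguishes ring A from ring C. This gives 17, which is achiral, so no chirality has to be carried up to this point. The forward step needs a chiral acid that selects one of two enantiotopic rings. It needs a nucleophilic ring carbon, which is why 17 carries acetonides and not open-chain catechol ethers. It also needs a leaving group that lets the acid turn over: a dimethylamino group on C4 (an enaminone version of 17) was rejected because the released amine would neutralise the catalyst and the protonated vinylogous amide would be too weak an electrophile for this arene. The closure must also outrun acid-induced heterolysis of the crowded C1–C2 bond.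

**17 ⇒ 15.** The bond C3–C4 is cut; C4 is a formyl carbon put on the only enolisable position of 15. The forward formylation must run cold, because the 2,2-disubstituted 1,3-diketone of 15 is open to retro-Claisen attack by alkoxide or amine at higher temperature.

**15 ⇒ 14 + 13.** The bond C2–C3 is cut, giving a stabilised diketone enolate and an α-bromoketone. The gain is convergence; the demand is C-alkylation, not O-alkylation, of a hindered tertiary enolate.

**14 ⇒ 6 + 11.** The bond C1–C2 is cut, giving a bis-aryl carbenium ion (from carbinol 6) and the enol of the symmetrical diketone 11. Both partners are symmetrical, so no selectivity issue arises; the acid must be mild enough to spare MOM ethers and acetonides.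

**6 ⇒ 3 ⇒ 2 ⇒ 1.** Both C1–aryl bonds are cut: two equivalents of the aryl anion from 3 add to a one-carbon formate electrophile. Compound 3 comes from 2 by O-methylation and 2 from 1 by bromination ortho to the phenol. The demand is ortho, not para, selectivity in the bromination.

**11 ⇒ 8 + 10; 13 ⇐ 8; 8 ⇐ 7; 10 ⇐ 9.** The diketone is cut at the central C–C bond (Claisen condensation). Compound 13 is the α-bromo derivative of 8, so one protected ketone serves twice. MOM is chosen on the aroyl phenols because it survives base, enolates and thiolate and leaves in the same acid step as the acetonides.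

## Other disconnections considered

**Alternative 1:** The cut removes all of ring A at once (C4a–C8a, C5–C6, C7–C8), which also opens ring B. In the forward direction CpCo(CO)2 would join the acyclic enediyne A1 (ethynyl on C4, methoxyethynyl on C1, C1 and C2 already configured) with bis(pinacolboryl)acetylene A2 in a [2+2+2] cycloaddition to give the 6,7-diboryl dihydronaphthalene A3; the two C–B bonds would then be oxidised to the catechol.
- In its favour: three C–C bonds and two rings form in one step; no aroyl group is sacrificed; and the substitution pattern of ring A is fixed by the alkyne partners, not by the nucleophilicity of an arene carbon. On this last point it is better than the chosen plan, whose closure relies on a carbon activated by one oxygen only.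
- Against it here: the step creates no stereocentre, so A1 must be made as a single enantiomer with the labile cis C1/C2 pair in an open chain, where C2–H is α to a ketone and C1–H is propargylic and benzylic. The ynol ether is acid-sensitive, the C3=C4 alkene can compete with A2 for the cobaltacycle, and oxidising A3 needs basic peroxide, which threatens the enone and C2.
- Comparison: structurally it ignores the identity of ring A and ring C, which the chosen plan uses as its source of chirality. Mechanistically it is a metal-templated cycloaddition with secure connectivity but no stereochemical role, whereas the chosen closure is less precedented but sets C1. In step economy the key step is richer in bonds, but an enantioselective route to A1 plus the oxidation would very probably make the whole sequence longer.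

**Alternative 2:** The cut is C1–C2 and C3–C4. Irradiation at 365 nm would convert the ortho-benzylbenzaldehyde A4 into its hydroxy-ortho-quinodimethane A5, which would add the cis-enedione A6 on a chiral titanium alkoxide (Ti(OiPr)4 with a chiral diol) to give the all-cis 4-hydroxytetralin A7; dehydration across C3–C4 would follow.
- In its favour: it is the most convergent plan, joining two halves of similar size. C1 and C2 and their cis relation are set in one suprafacial event from the alkene geometry of A6 and endo addition, which is better than setting C2 by a separate protonation. No aroyl group is sacrificed, and if it worked it would be shorter than the chosen route.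
- Against it here: A6 is prone to Z-to-E isomerisation under the same light and under Lewis acid, and the E isomer no longer guarantees the cis C1/C2 relation. A5 must form with its aryl group pointing outward. The chiral titanium reagent is needed in stoichiometric amount. The dehydration of A7 has to spare the epimerisable C2, and the enone product absorbs in the same region as the light used.
- Comparison: structurally it makes no use of the ring A/ring C identity. Mechanistically its relative stereocontrol is pericyclic and in principle firmer than a kinetic protonation, but its absolute control rests on a stoichiometric metal template, where the chosen plan uses a catalytic acid. On step economy it is the equal or the better of the chosen plan.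

**Alternative 3:** The cut is C1–C2. The racemic C1 carbinol A8, with the ring C 4-hydroxyl free, would ionise under a chiral phosphoric acid to the ring C para-quinone methide A9, and the enol of the ketone on C2 would add through C2 to give A10. A10 is the target skeleton with the ring C 4-hydroxyl free and the other five phenols as MOM ethers (five, not four: two on ring A, one on ring C, one on each aroyl group).
- In its favour: 1,6-addition of enols to para-quinone methides under chiral phosphoric acids is a well-established activation mode, so on precedent it is better than the chosen key step. It is stereoconvergent from a racemate, forms the C1–C2 bond and both stereocentres in the ring-closing step, and sacrifices no aroyl group.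
- Against it here: the closure creates C2 as a C–H centre in the same step, so the trans arrangement is the expected outcome. The product keeps a free phenol para to C1 and an enolisable ketone on C2, so ring opening back to A9 and C2 epimerisation can erode both selectivities. A8 is an enolisable 1,4-diketone (furan formation under acid) and needs one free phenol among six and two differently built aryl rings.
- Comparison: structurally it must differentiate ring A from ring C from the start, where the chosen plan keeps them identical until the key step. Mechanistically its activation is better precedented but its diastereocontrol points the wrong way; the chosen plan separates the two problems (catalyst for C1, kinetic protonation for C2). In step economy it avoids the sacrificial aroyl group and the retro-Claisen step but pays in protecting-group differentiation, so the two are about equal.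

Key step: step 11

Remark on the chemistry: 2,2-dimethyl-1,3-benzodioxol-4-ol (1) is assumed to be purchasable (otherwise one ketalisation of pyrogallol precedes step 1), and the catalyst antipode that furnishes (1S)-19 is the one used in step 11.

## Route

Step 1
Reactants: 1 2,2-dimethyl-1,3-benzodioxol-4-ol
Product: 2 5-bromo-2,2-dimethyl-1,3-benzodioxol-4-ol
Conditions: t-BuNH2 (2 equiv), Br2 (1 equiv), toluene, −78 °C to rt
Reagents that add atoms: bromine BrBr
Why: Amine-mediated ortho-bromination of a phenol: N-bromo-tert-butylamine is delivered through a hydrogen bond to the phenol OH, so substitution should occur at C5 (the only free ortho carbon, also para to O1) and not at C7; the amine buffers HBr, so the acetonide should survive.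

Step 2
Reactants: 2 5-bromo-2,2-dimethyl-1,3-benzodioxol-4-ol
Product: 3 5-bromo-4-methoxy-2,2-dimethyl-1,3-benzodioxole
Conditions: MeI, K2CO3, acetone, 50 °C
Reagents that add atoms: iodomethane CI
Why: Williamson O-methylation of the phenoxide; it fixes the methoxy group ortho to the future C1–aryl bond.

Step 3
Reactants: 3 5-bromo-4-methoxy-2,2-dimethyl-1,3-benzodioxole
Product: 6 bis(4-methoxy-2,2-dimethyl-1,3-benzodioxol-5-yl)methanol, via aryllithium 4 (not isolated), via aldehyde 5 (not isolated)
Conditions: n-BuLi (1.05 equiv), THF, −78 °C; HCO2Et (0.5 equiv), −78 to 0 °C; aq. NH4Cl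
Reagents that add atoms: ethyl formate CCOC=O
Why: Bromine–lithium exchange, then double addition of the aryllithium to a formate ester (the first addition gives aldehyde 5, which takes up the second equivalent); this is the standard route to symmetrical benzhydrols and makes both aryl groups of C1 from one bromide.

Step 4
Reactants: 7 4-hydroxyacetophenone
Product: 8 1-[4-(methoxymethoxy)phenyl]ethanone
Conditions: MOMCl, i-Pr2NEt, CH2Cl2, 0 °C to rt
Reagents that add atoms: chloromethyl methyl ether COCCl
Why: O-alkylation of the phenol with an α-chloro ether; MOM is stable to the bases, enolates and thiolate used later and leaves in the final acid step.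

Step 5
Reactants: 9 methyl 4-hydroxybenzoate
Product: 10 methyl 4-(methoxymethoxy)benzoate
Conditions: MOMCl, i-Pr2NEt, CH2Cl2, 0 °C to rt
Reagents that add atoms: chloromethyl methyl ether COCCl
Why: Same phenol protection as in step 4.

Step 6
Reactants: 8 1-[4-(methoxymethoxy)phenyl]ethanone; 10 methyl 4-(methoxymethoxy)benzoate
Product: 11 1,3-bis[4-(methoxymethoxy)phenyl]propane-1,3-dione
Conditions: NaH (2.2 equiv), THF, 60 °C; AcOH
Reagents that add atoms: none
Why: Crossed Claisen condensation of a methyl ketone enolate with a non-enolisable ester, driven by formation of the stable diketonate; the product is symmetrical.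

Step 7
Reactants: 8 1-[4-(methoxymethoxy)phenyl]ethanone
Product: 13 2-bromo-1-[4-(methoxymethoxy)phenyl]ethanone, via silyl enol ether 12 (not isolated)
Conditions: LiN(SiMe3)2, Me3SiCl, THF, −78 °C; NBS, −78 to 0 °C
Reagents that add atoms: N-bromosuccinimide O=C1CCC(=O)N1Br
Why: α-Bromination through the silyl enol ether gives the monobromide under neutral conditions, so no HBr is formed that could cleave the MOM ether.

Step 8
Reactants: 6 bis(4-methoxy-2,2-dimethyl-1,3-benzodioxol-5-yl)methanol; 11 1,3-bis[4-(methoxymethoxy)phenyl]propane-1,3-dione
Product: 14 2-[bis(4-methoxy-2,2-dimethyl-1,3-benzodioxol-5-yl)methyl]-1,3-bis[4-(methoxymethoxy)phenyl]propane-1,3-dione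
Conditions: TsOH·H2O (5 mol%), CH2Cl2, rt
Reagents that add atoms: none
Why: Acid-catalysed SN1 benzhydrylation of a 1,3-diketone: the carbinol ionises readily to a carbenium ion stabilised by a para oxygen on each ring, and the enol of 11 captures it at carbon; catalytic acid at room temperature should spare MOM ethers and acetonides.

Step 9
Reactants: 14 2-[bis(4-methoxy-2,2-dimethyl-1,3-benzodioxol-5-yl)methyl]-1,3-bis[4-(methoxymethoxy)phenyl]propane-1,3-dione; 13 2-bromo-1-[4-(methoxymethoxy)phenyl]ethanone
Product: 15 2-[bis(4-methoxy-2,2-dimethyl-1,3-benzodioxol-5-yl)methyl]-2-[4-(methoxymethoxy)benzoyl]-1,4-bis[4-(methoxymethoxy)phenyl]butane-1,4-dione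
Conditions: K2CO3, acetone, 50 °C
Reagents that add atoms: none
Why: C-alkylation of a 1,3-diketone enolate with an α-bromoketone, a soft, unhindered and very SN2-reactive electrophile; the tight potassium enolate in acetone favours carbon over oxygen, and the quaternary C2 formed cannot close to a furan.

Step 10
Reactants: 15 2-[bis(4-methoxy-2,2-dimethyl-1,3-benzodioxol-5-yl)methyl]-2-[4-(methoxymethoxy)benzoyl]-1,4-bis[4-(methoxymethoxy)phenyl]butane-1,4-dione
Product: 17 (Z)-3-[bis(4-methoxy-2,2-dimethyl-1,3-benzodioxol-5-yl)methyl]-2-(hydroxymethylidene)-3-[4-(methoxymethoxy)benzoyl]-1,4-bis[4-(methoxymethoxy)phenyl]butane-1,4-dione, via lithium enolate 16 (not isolated)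
Conditions: LiN(SiMe3)2 (1.3 equiv), THF, −78 °C; HCO2CH2CF3, −78 to −30 °C; AcOH
Reagents that add atoms: 2,2,2-trifluoroethyl formate O=COCC(F)(F)F
Why: Crossed Claisen formylation: the only enolisable position is deprotonated and the enolate is acylated by an activated formate; the low temperature and the poorly nucleophilic trifluoroethoxide should spare the non-enolisable 1,3-diketone from retro-Claisen cleavage, and the product is the chelated enol of the β-keto aldehyde.

Step 11
Reactants: 17 (Z)-3-[bis(4-methoxy-2,2-dimethyl-1,3-benzodioxol-5-yl)methyl]-2-(hydroxymethylidene)-3-[4-(methoxymethoxy)benzoyl]-1,4-bis[4-(methoxymethoxy)phenyl]butane-1,4-dione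
Product: 19 (1S)-8-methoxy-6,7-(isopropylidenedioxy)-1-(4-methoxy-2,2-dimethyl-1,3-benzodioxol-5-yl)-2,2,3-tris[4-(methoxymethoxy)benzoyl]-1,2-dihydronaphthalene, via C4 carbinol 18 (not isolated)
Conditions: 3,3'-bis(2,4,6-triisopropylphenyl)-1,1'-binaphthyl-2,2'-diyl N-triflylphosphoramide (10 mol%, enantiomer giving the drawn configuration), 5 Å MS, toluene, 0 °C to rt
Reagents that add atoms: none
Why: Proposed new method: the chiral acid protonates the formyl/enol unit of 17 (a vinylogous acid and the most basic carbonyl system present), giving a hydroxyallyl cation held by its two O–H groups to the chiral phosphoramidate; C6 of one benzodioxolyl ring (para to the dioxole oxygen that becomes O7) attacks C4, rearomatisation gives carbinol 18, and loss of water across C3–C4 gives the enone and returns the acid; the closest known reaction types are Bradsher-type cyclodehydration of ortho-benzyl aryl carbonyl compounds and chiral phosphoric acid catalysed desymmetrising intramolecular Friedel–Crafts reactions, here extended to a β-keto aldehyde electrophile on a bis-aryl methine. Ring B closes in a 6-exo-trig Friedel–Crafts mode, the C4=O bond lying outside the new ring C1–C2–C3–C4–C4a–C8a. C1 becomes stereogenic only because one of its two enantiotopic aryl groups bonds to C4; the choice is made by the chiral anion held next to C4 in the contact ion pair, whose bulky 3,3' groups distinguish the two rings flanking C1, and the catalyst antipode is chosen to give (1S). C2 carries two identical aroyl groups and C3 is planar in the product, so no second stereocentre can mismatch and no cis/trans issue arises. Regiochemistry is secured by the substrate: this ring carbon is the only one that reaches C4 through a six-membered transition state, and the acetonide keeps the lone pair of the para oxygen in conjugation, whereas an open-chain ether flanked by two oxygens would be twisted and leave the carbon unactivated. Turnover is secured by the hydroxyl leaving group, since water goes into the sieves whereas an amine would neutralise the catalyst and weaken the electrophile. The closure must outrun acid-induced heterolysis of the crowded C1–C2 bond, hence the low temperature and apolar solvent.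

Step 12
Reactants: 19 (1S)-8-methoxy-6,7-(isopropylidenedioxy)-1-(4-methoxy-2,2-dimethyl-1,3-benzodioxol-5-yl)-2,2,3-tris[4-(methoxymethoxy)benzoyl]-1,2-dihydronaphthalene
Product: 21 (1S,2S)-8-methoxy-6,7-(isopropylidenedioxy)-1-(4-methoxy-2,2-dimethyl-1,3-benzodioxol-5-yl)-2,3-bis[4-(methoxymethoxy)benzoyl]-1,2-dihydronaphthalene, via sodium dienolate 20 (not isolated)
Conditions: EtSNa (1.3 equiv), THF–DMF, −40 to −10 °C, degassed; AcOH, THF, −78 °C
Reagents that add atoms: none
Why: Retro-Claisen acyl transfer: the thiolate adds to one of the two C2 aroyl carbonyls (either gives the same product), and the adduct fragments to a thioester and the extended enolate 20 with relief of the quaternary centre; kinetic protonation at C2 from the face away from the C1 aryl (held pseudoaxial by the C8 methoxy and the exocyclic enolate) places H trans to the aryl and the aroyl cis to it, which is (2S). The C3 aroyl is a vinyl ketone and cannot fragment, and the weakly basic thiolate medium should not re-enolise the product.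

Step 13
Reactants: 21 (1S,2S)-8-methoxy-6,7-(isopropylidenedioxy)-1-(4-methoxy-2,2-dimethyl-1,3-benzodioxol-5-yl)-2,3-bis[4-(methoxymethoxy)benzoyl]-1,2-dihydronaphthalene
Product: 22 (1S,2S)-1-(3,4-dihydroxy-2-methoxyphenyl)-6,7-dihydroxy-8-methoxy-2,3-bis(4-hydroxybenzoyl)-1,2-dihydronaphthalene
Conditions: TFA–H2O–CH2Cl2 (9:1:10), 0 °C, Ar; cold pH 6 buffer
Reagents that add atoms: none
Why: Acid hydrolysis of the two MOM acetals and the two catechol acetonides; the methyl ethers are stable, no bond at C1 or C2 is touched, and the cold, short exposure is chosen to stay ahead of acid-catalysed enolisation at C2.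

## Compound list

1 | 2,2-dimethyl-1,3-benzodioxol-4-ol | CC1(C)Oc2cccc(O)c2O1 | starting material
2 | 5-bromo-2,2-dimethyl-1,3-benzodioxol-4-ol | CC1(C)Oc2ccc(Br)c(O)c2O1 | intermediate
3 | 5-bromo-4-methoxy-2,2-dimethyl-1,3-benzodioxole | COc1c(Br)ccc2OC(C)(C)Oc12 | intermediate
4 | (4-methoxy-2,2-dimethyl-1,3-benzodioxol-5-yl)lithium | [Li]c1ccc2OC(C)(C)Oc2c1OC | intermediate
5 | 4-methoxy-2,2-dimethyl-1,3-benzodioxole-5-carbaldehyde | COc1c(C=O)ccc2OC(C)(C)Oc12 | intermediate
6 | bis(4-methoxy-2,2-dimethyl-1,3-benzodioxol-5-yl)methanol | OC(c1ccc2OC(C)(C)Oc2c1OC)c1ccc2OC(C)(C)Oc2c1OC | intermediate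
7 | 4-hydroxyacetophenone | CC(=O)c1ccc(O)cc1 | starting material
8 | 1-[4-(methoxymethoxy)phenyl]ethanone | CC(=O)c1ccc(OCOC)cc1 | intermediate
9 | methyl 4-hydroxybenzoate | COC(=O)c1ccc(O)cc1 | starting material
10 | methyl 4-(methoxymethoxy)benzoate | COC(=O)c1ccc(OCOC)cc1 | intermediate
11 | 1,3-bis[4-(methoxymethoxy)phenyl]propane-1,3-dione | COCOc1ccc(cc1)C(=O)CC(=O)c1ccc(OCOC)cc1 | intermediate
12 | {1-[4-(methoxymethoxy)phenyl]ethenyloxy}trimethylsilane | C=C(O[Si](C)(C)C)c1ccc(OCOC)cc1 | intermediate
13 | 2-bromo-1-[4-(methoxymethoxy)phenyl]ethanone | BrCC(=O)c1ccc(OCOC)cc1 | intermediate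
14 | 2-[bis(4-methoxy-2,2-dimethyl-1,3-benzodioxol-5-yl)methyl]-1,3-bis[4-(methoxymethoxy)phenyl]propane-1,3-dione | COCOc1ccc(cc1)C(=O)C(C(=O)c1ccc(OCOC)cc1)C(c1ccc2OC(C)(C)Oc2c1OC)c1ccc2OC(C)(C)Oc2c1OC | intermediate
15 | 2-[bis(4-methoxy-2,2-dimethyl-1,3-benzodioxol-5-yl)methyl]-2-[4-(methoxymethoxy)benzoyl]-1,4-bis[4-(methoxymethoxy)phenyl]butane-1,4-dione | COCOc1ccc(cc1)C(=O)CC(C(=O)c1ccc(OCOC)cc1)(C(=O)c1ccc(OCOC)cc1)C(c1ccc2OC(C)(C)Oc2c1OC)c1ccc2OC(C)(C)Oc2c1OC | intermediate
16 | lithium (Z)-enolate of 15 (enolate of the C4 ketone, C3=C4 of the butanedione chain) | [Li+].[O-]/C(=C\C(C(=O)c1ccc(OCOC)cc1)(C(=O)c1ccc(OCOC)cc1)C(c1ccc2OC(C)(C)Oc2c1OC)c1ccc2OC(C)(C)Oc2c1OC)c1ccc(OCOC)cc1 | intermediate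
17 | (Z)-3-[bis(4-methoxy-2,2-dimethyl-1,3-benzodioxol-5-yl)methyl]-2-(hydroxymethylidene)-3-[4-(methoxymethoxy)benzoyl]-1,4-bis[4-(methoxymethoxy)phenyl]butane-1,4-dione (chelated enol of the 2-formyl triketone; achiral) | O/C=C(\C(=O)c1ccc(OCOC)cc1)C(C(=O)c1ccc(OCOC)cc1)(C(=O)c1ccc(OCOC)cc1)C(c1ccc2OC(C)(C)Oc2c1OC)c1ccc2OC(C)(C)Oc2c1OC | intermediate
18 | (1S)-4-hydroxy-8-methoxy-6,7-(isopropylidenedioxy)-1-(4-methoxy-2,2-dimethyl-1,3-benzodioxol-5-yl)-2,2,3-tris[4-(methoxymethoxy)benzoyl]-1,2,3,4-tetrahydronaphthalene (C3 and C4 undefined) | COc1c([C@H]2c3c(cc4OC(C)(C)Oc4c3OC)C(O)C(C(=O)c3ccc(OCOC)cc3)C2(C(=O)c2ccc(OCOC)cc2)C(=O)c2ccc(OCOC)cc2)ccc2OC(C)(C)Oc12 | intermediate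
19 | (1S)-8-methoxy-6,7-(isopropylidenedioxy)-1-(4-methoxy-2,2-dimethyl-1,3-benzodioxol-5-yl)-2,2,3-tris[4-(methoxymethoxy)benzoyl]-1,2-dihydronaphthalene | COc1c([C@H]2c3c(cc4OC(C)(C)Oc4c3OC)C=C(C(=O)c3ccc(OCOC)cc3)C2(C(=O)c2ccc(OCOC)cc2)C(=O)c2ccc(OCOC)cc2)ccc2OC(C)(C)Oc12 | intermediate
20 | sodium dienolate of 21 (C2=C(O−)Ar exocyclic to ring B, C1 R) | COc1c([C@H]2c3c(cc4OC(C)(C)Oc4c3OC)C=C(C(=O)c3ccc(OCOC)cc3)C2=C([O-])c2ccc(OCOC)cc2)ccc2OC(C)(C)Oc12.[Na+] | intermediate
21 | (1S,2S)-8-methoxy-6,7-(isopropylidenedioxy)-1-(4-methoxy-2,2-dimethyl-1,3-benzodioxol-5-yl)-2,3-bis[4-(methoxymethoxy)benzoyl]-1,2-dihydronaphthalene (C1 aryl and C2 aroyl cis) | COc1c([C@H]2c3c(cc4OC(C)(C)Oc4c3OC)C=C(C(=O)c3ccc(OCOC)cc3)[C@H]2C(=O)c2ccc(OCOC)cc2)ccc2OC(C)(C)Oc12 | intermediate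
22 | (1S,2S)-1-(3,4-dihydroxy-2-methoxyphenyl)-6,7-dihydroxy-8-methoxy-2,3-bis(4-hydroxybenzoyl)-1,2-dihydronaphthalene | COc1c([C@H]2c3c(cc(O)c(O)c3OC)C=C(C(=O)c3ccc(O)cc3)[C@H]2C(=O)c2ccc(O)cc2)ccc(O)c1O | target

## Step count and least certain steps

Total: 13 steps. Longest linear sequence: 9 steps (steps 1, 2, 3, 8, 9, 10, 11, 12, 13).

**Step 11 (key step, the one step beyond known chemistry).** What may go wrong:
- the closure may be slow, because the attacking carbon is activated by a single para oxygen;
- the catalyst may discriminate poorly between two enantiotopic rings that lie three bonds from the electrophilic carbon;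
- the acid may instead cause heterolysis of the C1–C2 bond (loss of the stabilised bis-aryl carbenium ion, possibly assisted by cyclisation of an aroyl oxygen onto C4 towards a furan);
- reversible ionisation at C1 of the product may erode the enantiomeric purity.

Fallback with known chemistry: from 17, cyclodehydration with an achiral Brønsted acid (diphenyl hydrogen phosphate or TsOH, toluene, 5 Å MS; Bradsher-type closure) should give the racemic dihydronaphthalene F1, which is resolved by preparative chromatography on a chiral stationary phase. The route is rejoined at 19.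

**Step 9.** What may go wrong: O-alkylation of the hindered tertiary enolate, or no reaction at the crowded carbon. Fallback: invert the order of bond formation. From 11, alkylation of the unhindered diketone with 13 (K2CO3, acetone) should give the triketone 2-[4-(methoxymethoxy)benzoyl]-1,4-bis[4-(methoxymethoxy)phenyl]butane-1,4-dione F2. The quaternary centre is then made by SN1 capture of the carbenium ion from 6 (catalytic TsOH, or hexafluoroisopropanol as solvent), kept mild to avoid furan formation from this enolisable 1,4-diketone. The route is rejoined at 15.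

**Step 10.** What may go wrong: slow C-formylation at a neopentyl-type enolate, O-formylation, or retro-Claisen cleavage or acyl migration in the 1,3-diketone. Fallback: from 15, condensation with tert-butoxybis(dimethylamino)methane (toluene, 70 °C) to the dimethylaminomethylene ketone F3, followed by mild hydrolysis of the vinylogous amide (aqueous AcOH–THF or wet silica gel). The route is rejoined at 17.

**Step 12.** What may go wrong: conjugate addition of the thiolate at C4 instead of carbonyl addition; reluctance of the hindered carbonyl to fragment; protonation at C4 or from the face of the C1 aryl; air oxidation of the dienolate towards the naphthalene. Fallback: separate the cleavage from the stereochemical event. From 19, classical retro-Claisen cleavage with NaOMe in MeOH–THF at 0 °C (the by-product is 10) should give the monoketone under equilibrating conditions, expected to be rich in the (1S,2R)-trans epimer F4. F4 is then deprotonated with LiN(SiMe3)2 in THF at −78 °C and the dienolate quenched cold with pivalic acid. The route is rejoined at 21.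

**Step 13.** What may go wrong: acid-catalysed enolisation of C2 during the hydrolysis, leading to epimerisation towards trans; alkylation of the electron-rich rings by released formaldehyde; oxidation of the catechols. Fallback: move the stereochemical event behind the deprotection. From 21, the same acid hydrolysis is run to completion without regard to C2, giving 22 mixed with its (1S,2R)-trans epimer F5. The mixture is silylated on all six phenols (Me3SiCl, imidazole) to the hexakis(trimethylsilyl) ether F6. F6 is deprotonated at C2 with LiN(SiMe3)2 at −78 °C to the lithium dienolate F7, which is protonated cold with AcOH to the cis hexakis(trimethylsilyl) ether F8. The silyl ethers are removed with citric acid in methanol at 0 °C, under which C2 should not enolise. The route is rejoined at 22.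

## Further compounds

F1 | step 11 | racemic 8-methoxy-6,7-(isopropylidenedioxy)-1-(4-methoxy-2,2-dimethyl-1,3-benzodioxol-5-yl)-2,2,3-tris[4-(methoxymethoxy)benzoyl]-1,2-dihydronaphthalene | COc1c(C2c3c(cc4OC(C)(C)Oc4c3OC)C=C(C(=O)c3ccc(OCOC)cc3)C2(C(=O)c2ccc(OCOC)cc2)C(=O)c2ccc(OCOC)cc2)ccc2OC(C)(C)Oc12
F2 | step 9 | 2-[4-(methoxymethoxy)benzoyl]-1,4-bis[4-(methoxymethoxy)phenyl]butane-1,4-dione | COCOc1ccc(cc1)C(=O)CC(C(=O)c1ccc(OCOC)cc1)C(=O)c1ccc(OCOC)cc1
F3 | step 10 | 3-[bis(4-methoxy-2,2-dimethyl-1,3-benzodioxol-5-yl)methyl]-2-(dimethylaminomethylidene)-3-[4-(methoxymethoxy)benzoyl]-1,4-bis[4-(methoxymethoxy)phenyl]butane-1,4-dione | CN(C)/C=C(/C(=O)c1ccc(OCOC)cc1)C(C(=O)c1ccc(OCOC)cc1)(C(=O)c1ccc(OCOC)cc1)C(c1ccc2OC(C)(C)Oc2c1OC)c1ccc2OC(C)(C)Oc2c1OC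
F4 | step 12 | (1S,2R)-8-methoxy-6,7-(isopropylidenedioxy)-1-(4-methoxy-2,2-dimethyl-1,3-benzodioxol-5-yl)-2,3-bis[4-(methoxymethoxy)benzoyl]-1,2-dihydronaphthalene (trans epimer of 21) | COc1c([C@H]2c3c(cc4OC(C)(C)Oc4c3OC)C=C(C(=O)c3ccc(OCOC)cc3)[C@@H]2C(=O)c2ccc(OCOC)cc2)ccc2OC(C)(C)Oc12
F5 | step 13 | (1S,2R)-1-(3,4-dihydroxy-2-methoxyphenyl)-6,7-dihydroxy-8-methoxy-2,3-bis(4-hydroxybenzoyl)-1,2-dihydronaphthalene (trans epimer of 22) | COc1c([C@H]2c3c(cc(O)c(O)c3OC)C=C(C(=O)c3ccc(O)cc3)[C@@H]2C(=O)c2ccc(O)cc2)ccc(O)c1O
F6 | step 13 | hexakis(trimethylsilyl) ether of the C2-epimeric mixture of 22 and F5 (C1 S, C2 undefined) | COc1c([C@H]2c3c(cc(O[Si](C)(C)C)c(O[Si](C)(C)C)c3OC)C=C(C(=O)c3ccc(O[Si](C)(C)C)cc3)C2C(=O)c2ccc(O[Si](C)(C)C)cc2)ccc(O[Si](C)(C)C)c1O[Si](C)(C)C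
F7 | step 13 | lithium dienolate of F6 (C2=C(O−)Ar exocyclic to ring B) | COc1c([C@H]2c3c(cc(O[Si](C)(C)C)c(O[Si](C)(C)C)c3OC)C=C(C(=O)c3ccc(O[Si](C)(C)C)cc3)C2=C([O-])c2ccc(O[Si](C)(C)C)cc2)ccc(O[Si](C)(C)C)c1O[Si](C)(C)C.[Li+]
F8 | step 13 | (1S,2S)-hexakis(trimethylsilyl) ether of 22 | COc1c([C@H]2c3c(cc(O[Si](C)(C)C)c(O[Si](C)(C)C)c3OC)C=C(C(=O)c3ccc(O[Si](C)(C)C)cc3)[C@H]2C(=O)c2ccc(O[Si](C)(C)C)cc2)ccc(O[Si](C)(C)C)c1O[Si](C)(C)C
A1 | alternative 1 | acyclic enediyne: (E)-C3=C4 with ethynyl on C4, methoxyethynyl and 2-methoxy-3,4-bis(methoxymethoxy)phenyl on C1, 4-(methoxymethoxy)benzoyl on C2 and C3, C1 and C2 configured as in the target | COC#C[C@H](c1ccc(OCOC)c(OCOC)c1OC)[C@H](C(=O)c1ccc(OCOC)cc1)/C(C(=O)c1ccc(OCOC)cc1)=C\C#C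
A2 | alternative 1 | bis(pinacolboryl)acetylene, 2,2'-(ethyne-1,2-diyl)bis(4,4,5,5-tetramethyl-1,3,2-dioxaborolane) | CC1(C)OB(OC1(C)C)C#CB1OC(C)(C)C(C)(C)O1
A3 | alternative 1 | (1S,2S)-6,7-bis(pinacolboryl)-8-methoxy-1-[2-methoxy-3,4-bis(methoxymethoxy)phenyl]-2,3-bis[4-(methoxymethoxy)benzoyl]-1,2-dihydronaphthalene | COc1c([C@H]2c3c(cc(B4OC(C)(C)C(C)(C)O4)c(B4OC(C)(C)C(C)(C)O4)c3OC)C=C(C(=O)c3ccc(OCOC)cc3)[C@H]2C(=O)c2ccc(OCOC)cc2)ccc(OCOC)c1OCOC
A4 | alternative 2 | 3-methoxy-2-[2-methoxy-3,4-bis(methoxymethoxy)benzyl]-4,5-bis(methoxymethoxy)benzaldehyde | COc1c(Cc2c(C=O)cc(OCOC)c(OCOC)c2OC)ccc(OCOC)c1OCOC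
A5 | alternative 2 | hydroxy-ortho-quinodimethane (photoenol) of A4, hydroxyl and aryl both pointing outward | O/C=C1\C=C(OCOC)C(OCOC)=C(OC)/C1=C\c1ccc(OCOC)c(OCOC)c1OC
A6 | alternative 2 | (Z)-1,4-bis[4-(methoxymethoxy)phenyl]but-2-ene-1,4-dione | COCOc1ccc(cc1)C(=O)/C=C\C(=O)c1ccc(OCOC)cc1
A7 | alternative 2 | all-cis 4-hydroxy-8-methoxy-6,7-bis(methoxymethoxy)-1-[2-methoxy-3,4-bis(methoxymethoxy)phenyl]-2,3-bis[4-(methoxymethoxy)benzoyl]-1,2,3,4-tetrahydronaphthalene | COc1c([C@H]2c3c(cc(OCOC)c(OCOC)c3OC)[C@@H](O)[C@@H](C(=O)c3ccc(OCOC)cc3)[C@H]2C(=O)c2ccc(OCOC)cc2)ccc(OCOC)c1OCOC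
A8 | alternative 3 | racemic C1 carbinol: ring A bearing CH(OH)(4-hydroxy-2-methoxy-3-(methoxymethoxy)phenyl) at C8a and the (E)-2-aroyl-4-aryl-4-oxobut-1-enyl chain at C4a | COc1c(C(O)c2c(/C=C(\CC(=O)c3ccc(OCOC)cc3)C(=O)c3ccc(OCOC)cc3)cc(OCOC)c(OCOC)c2OC)ccc(O)c1OCOC
A9 | alternative 3 | ring C para-quinone methide derived from A8 | COC1=C(OCOC)C(=O)C=CC1=Cc1c(/C=C(\CC(=O)c2ccc(OCOC)cc2)C(=O)c2ccc(OCOC)cc2)cc(OCOC)c(OCOC)c1OC
A10 | alternative 3 | (1S,2S)-1-[4-hydroxy-2-methoxy-3-(methoxymethoxy)phenyl]-8-methoxy-6,7-bis(methoxymethoxy)-2,3-bis[4-(methoxymethoxy)benzoyl]-1,2-dihydronaphthalene (five MOM ethers) | COc1c([C@H]2c3c(cc(OCOC)c(OCOC)c3OC)C=C(C(=O)c3ccc(OCOC)cc3)[C@H]2C(=O)c2ccc(OCOC)cc2)ccc(O)c1OCOC
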